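You go wrong here if you treat the open intermediate as an end product that climbs with conversion, because it is also a reagent, consumed by the second intermediate on the way to target.

    substrate → open intermediate (k1 = 5.63 × 10⁻⁵ s⁻¹, Ea1 = 102 kJ mol⁻¹)
    partner → second intermediate (k2 = 4.47 × 10⁻⁵ s⁻¹, Ea2 = 101 kJ mol⁻¹)
    open intermediate + second intermediate → target (k3 = 0.00451 M⁻¹ s⁻¹, Ea3 = 60.0 kJ mol⁻¹)
    2 second intermediate → homo product (k4 = 0.00150 M⁻¹ s⁻¹, Ea4 = 81.0 kJ mol⁻¹)
    second intermediate + capture agent → trapped intermediate (k5 = 6.33 × 10⁻⁵ M⁻¹ s⁻¹, Ea5 = 78.0 kJ mol⁻¹)
    (constants at 35 °C)

in all of them: substrate 0.39 M; partner 0.950 equiv; capture agent 7.80 mM; time 25 h
- grey: temperature 55 °C
- green: temperature 35 °C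
- blue: temperature −5 °C
- violet: temperature 15 °C

- where a step has two of a species, its rate is k times that concentration squared, and two are used at each turn
- constants are those at 35 °C; use the activation energies for any other temperature

* the flask that comes out highest in amount of open intermediate, in percent of the substrate charged, or "all alike" when all lie within 1.5 percentage points (grey / green / blue / violet / all alike)
* open intermediate at the end, in percent of the substrate charged, grey
* open intermediate at the end, in percent of the substrate charged, green
* open intermediate at the end, in percent of the substrate charged, blue
* open intermediate at the end, in percent of the substrate charged, violet

The bench rule says that early on, whatever substrate has opened still stands as open intermediate, so its percentage equals the substrate's conversion. Scaled to blue with the activation energy, that gives 1.33%. Where does the rule stop? Compare rates at one moment. The open intermediate forms at the first constant times [substrate], and it drains at a pseudo-first-order constant equal to the coupling constant times [second intermediate]. That comparison drifts, since [second intermediate] starts from nothing and at first grows as the partner's constant times [partner] times the time. Summed over a run short enough for these early forms to hold, with [substrate] and [partner] near their charges and the other losses of second intermediate left aside, the share of formed open intermediate that has already coupled is the coupling constant times the partner's constant times the starting [partner] times the square of the time, over 3. Call this the coupling number: 0.0171 for blue. That is far below one, so the rule stands in blue. Its border lies near one. In violet the number is 2.57 and in green 202, both past the border. For violet the rule therefore gives a ceiling, 27.4%, and my reckoning ends there without naming a winner.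

The forecast names grey highest, with 25.4% there, 18.2% in green, 13% in violet and 1.31% in blue, on the ground that “Hotter flasks give more because homo-coupling wastes more partner”.

The simulation gives grey highest, at 24.8%, then 18.4% in green, 13.0% in violet and 1.30% in blue, so the forecast stands within its tolerance. In blue, the half-life of the open intermediate by the coupling at 12.5 h is 28 d, longer than the run's 25 h. The coupled share read from blue's end, 1.67%, sits beside a coupling number of 0.0171.

Now take a second flask: blue repeated warmer, with all amounts and the time held. At 10 °C the bench rule says 14.0%, but the coupling number is 0.785, close to the border, so the rule should overshoot. That neighbour holds 9.05% open intermediate, with 86.0% of the substrate left.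

Its constants are assumed; the rest is arithmetic.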